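## Retrosynthetic overview

1. The last step acylates the C9 alcohol. The C7 senecioate is carried from the acyclic stage and the C9 hydroxyl only appears in the cyclobutane-forming step, so the two esters never compete (longipinane numbering).
2. Ring C (cyclobutane) is cut at the C2–C7 bond (farnesyl numbering), mirroring himachalyl cation → longipinyl cation. A 7,8-epoxide of a cis-fused himachalane enone opens at its tertiary carbon and is captured by the γ-carbon of the extended silyl dienol ether, which also unveils the C8 (longipinane C9) alcohol.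
3. The himachalane is cut at C1–C6 and C3–C4, back to an acyclic diketo-enone that already holds the C1–C11 bond. An intramolecular Michael addition (enone C1 as allyl-cation surrogate, ketone enamine C6 as olefin surrogate) closes the seven-membered ring B, then aldol condensation closes ring A.
4. The acyclic chain comes from m-xylene (Birch reduction, then mono-ozonolysis gives the Z-alkene, ketone and aldehyde), an isobutyraldehyde enol silane (asymmetric Mukaiyama aldol, the only reagent-controlled stereocenter), senecioyl chloride and an acetonyl ylide.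
5. Ring order: B (seven-membered) → A (six-membered) in one flask → C (four-membered).

Assumption: the presumed biosynthesis is farnesyl diphosphate → humulyl cation (C1–C11) → himachalyl cation (C1–C6) → longipinyl cation (C2–C7) → α-longipinene → oxidation and acylation.
Assumption: the (S)-valine-derived oxazaborolidinone gives the 3R aldol 7; if the facial sense proves opposite, the (R)-valine-derived catalyst is used.
Convention: longipinane numbering for 17, 18 and 20 is C1 (C=O), C2=C3(CH3), C4 and C11 bridgeheads, C5 and C10 one-carbon bridges, C6 C(CH3)2, C7–C8–C9 the oxygenated chain.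

## Route

Step 1
Reactants: 1 m-xylene (1,3-dimethylbenzene)
Product: 2 1,5-dimethylcyclohexa-1,4-diene
Conditions: Li, NH3 (l), EtOH, Et2O, −78 to −33 °C
Reagents that add atoms: none
Why: Birch reduction leaves the two methyl-bearing carbons sp2 and gives the 2,5-dihydro (skipped) diene, with no stereocenter formed.

Step 2
Reactants: 2 1,5-dimethylcyclohexa-1,4-diene
Product: 4 (3Z)-4-methyl-6-oxohept-3-enal, via ozonide 3 (not isolated)
Conditions: O3 (0.95 equiv), CH2Cl2, −78 °C; then Me2S, −78 °C to rt
Reagents that add atoms: ozone, O=[O+][O-]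
Why: Ozonolysis with reductive work-up, where the two trisubstituted alkenes are equivalent so sub-stoichiometric ozone cleaves one of them and the ring geometry of the surviving alkene becomes the Z configuration.

Step 3
Reactants: 4 (3Z)-4-methyl-6-oxohept-3-enal; 5 trimethyl[(2-methylprop-1-en-1-yl)oxy]silane
Product: 7 (3R,5Z)-3-hydroxy-2,2,6-trimethyl-8-oxonon-5-enal, via silyl ether 6 (not isolated)
Conditions: (S)-4-isopropyl-3-tosyl-1,3,2-oxazaborolidin-5-one (20 mol%), EtNO2, −78 °C; then 1 M HCl, THF, 0 °C
Reagents that add atoms: none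
Why: Proposed new method: a Mukaiyama cross-aldol of an aldehyde-derived enol silane under a Kiyooka-type chiral oxazaborolidinone, in which the boron Lewis acid binds the aldehyde of 4 in preference to the ketone and shields one face so that the carbinol carbon forms R, while the α-quaternary product can neither enolise nor add again; closest known reaction types are the Kiyooka aldol of ketene silyl acetals and the achiral Lewis acid Mukaiyama aldol of this same enol silane.

Step 4
Reactants: 7 (3R,5Z)-3-hydroxy-2,2,6-trimethyl-8-oxonon-5-enal; 8 3-methylbut-2-enoyl chloride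
Product: 9 (3R,5Z)-2,2,6-trimethyl-1,8-dioxonon-5-en-3-yl 3-methylbut-2-enoate
Conditions: pyridine, DMAP (cat.), CH2Cl2, 0 °C to rt
Reagents that add atoms: none
Why: DMAP-catalysed esterification installs the final senecioate without touching the stereocenter and blocks retro-aldol and retro-vinylogous-aldol cleavage of the β-oxygenated neopentyl unit in later steps.

Step 5
Reactants: 9 (3R,5Z)-2,2,6-trimethyl-1,8-dioxonon-5-en-3-yl 3-methylbut-2-enoate; 10 1-(triphenyl-λ5-phosphanylidene)propan-2-one
Product: 11 (3E,6R,8Z)-5,5,9-trimethyl-2,11-dioxododeca-3,8-dien-6-yl 3-methylbut-2-enoate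
Conditions: PhMe, 90 °C
Reagents that add atoms: none
Why: Wittig olefination with a stabilised ylide reacts only with the aldehyde (not the methyl ketone or ester) and gives the E enone.

Step 6
Reactants: 11 (3E,6R,8Z)-5,5,9-trimethyl-2,11-dioxododeca-3,8-dien-6-yl 3-methylbut-2-enoate
Product: 14 (1S,3R,7R)-2,2,6,10-tetramethyl-8-oxobicyclo[5.4.0]undeca-5,9-dien-3-yl 3-methylbut-2-enoate, via Michael adduct 12 (not isolated), via aldol 13 (not isolated)
Conditions: pyrrolidine (0.5 equiv), AcOH (0.5 equiv), PhMe, 50 °C
Reagents that add atoms: none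
Why: A Robinson-type annulation in which the enamine of the β,γ-unsaturated methyl ketone adds through its α-carbon to the enone (intramolecular Michael addition, seven-membered ring) and the acetyl methyl then condenses with the less hindered methyl ketone (aldol condensation, ring A); the ester sits pseudo-equatorial and directs the new ring-fusion carbon C1 by 1,3-induction, and the epimerisable C7–H settles to the cis ring fusion.

Step 7
Reactants: 14 (1S,3R,7R)-2,2,6,10-tetramethyl-8-oxobicyclo[5.4.0]undeca-5,9-dien-3-yl 3-methylbut-2-enoate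
Product: 15 (1S,3R,5R,6S,7R)-5,6-epoxy-2,2,6,10-tetramethyl-8-oxobicyclo[5.4.0]undec-9-en-3-yl 3-methylbut-2-enoate
Conditions: mCPBA, CH2Cl2, 0 °C
Reagents that add atoms: mCPBA (3-chloroperoxybenzoic acid), OOC(=O)c1cccc(Cl)c1
Why: Prilezhaev epoxidation takes the only electron-rich alkene (enone and senecioate alkenes are electron-poor) from the convex face anti to ring A and to the ester, syn to the ring-fusion hydrogens, which sets C5 as R and C6 as S.

Step 8
Reactants: 15 (1S,3R,5R,6S,7R)-5,6-epoxy-2,2,6,10-tetramethyl-8-oxobicyclo[5.4.0]undec-9-en-3-yl 3-methylbut-2-enoate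
Product: 18 (4R,5S,7R,9R,10R,11R)-9-hydroxy-1-oxolongipin-2-en-7-yl 3-methylbut-2-enoate, via silyl dienol ether 16 (not isolated), via silyl ether 17 (not isolated)
Conditions: TMSOTf (1.1 equiv), Et3N (1.2 equiv), CH2Cl2, 0 °C; then TMSOTf (0.3 equiv), −78 to −40 °C; then 1 M HCl, THF, 0 °C
Reagents that add atoms: none
Why: Proposed new method: soft enolisation gives the thermodynamic extended silyl dienol ether (the alternative α′-CH is tertiary and hindered), then the silyl Lewis acid activates the epoxide, which opens at its tertiary carbon while the γ-carbon of the dienol ether, held on the opposite face by the cis ring fusion, attacks with inversion in a 4-exo closure to give the bicyclo[3.1.1]heptenone after silyl transfer, with epoxide strain release and the enol ether-to-enone change paying for the cyclobutane, which fixes C4 and C10 and leaves the C9 oxygen anti to the new bond; closest known reaction types are Lewis acid Mukaiyama-type and vinylogous Mukaiyama epoxide openings and the Stork 4-exo epoxynitrile cyclisation.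

Step 9
Reactants: 18 (4R,5S,7R,9R,10R,11R)-9-hydroxy-1-oxolongipin-2-en-7-yl 3-methylbut-2-enoate; 19 3-methylbutanoyl chloride
Product: 20 (4R,5S,7R,9R,10R,11R)-9-(3-methylbutanoyloxy)-1-oxolongipin-2-en-7-yl 3-methylbut-2-enoate
Conditions: pyridine, DMAP (cat.), CH2Cl2, rt
Reagents that add atoms: none
Why: DMAP-catalysed esterification of the only free hydroxyl gives the target without touching any stereocenter.

## Compound list

1 | m-xylene (1,3-dimethylbenzene) | Cc1cccc(C)c1 | starting material
2 | 1,5-dimethylcyclohexa-1,4-diene | CC1=CCC=C(C)C1 | intermediate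
3 | 1,3-dimethyl-7,8,9-trioxabicyclo[4.2.1]non-3-ene (racemic mono-ozonide, not isolated) | CC12CC(C)=CCC(OO1)O2 | intermediate
4 | (3Z)-4-methyl-6-oxohept-3-enal | CC(=O)C/C(C)=C\CC=O | intermediate
5 | trimethyl[(2-methylprop-1-en-1-yl)oxy]silane | CC(C)=CO[Si](C)(C)C | starting material
6 | (3R,5Z)-2,2,6-trimethyl-8-oxo-3-(trimethylsilyloxy)non-5-enal (not isolated) | CC(=O)C/C(C)=C\C[C@@H](O[Si](C)(C)C)C(C)(C)C=O | intermediate
7 | (3R,5Z)-3-hydroxy-2,2,6-trimethyl-8-oxonon-5-enal | CC(=O)C/C(C)=C\C[C@@H](O)C(C)(C)C=O | intermediate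
8 | 3-methylbut-2-enoyl chloride (senecioyl chloride) | CC(C)=CC(Cl)=O | starting material
9 | (3R,5Z)-2,2,6-trimethyl-1,8-dioxonon-5-en-3-yl 3-methylbut-2-enoate | CC(=O)C/C(C)=C\C[C@@H](OC(=O)C=C(C)C)C(C)(C)C=O | intermediate
10 | 1-(triphenyl-λ5-phosphanylidene)propan-2-one | CC(=O)C=P(c1ccccc1)(c1ccccc1)c1ccccc1 | starting material
11 | (3E,6R,8Z)-5,5,9-trimethyl-2,11-dioxododeca-3,8-dien-6-yl 3-methylbut-2-enoate | CC(=O)C/C(C)=C\C[C@@H](OC(=O)C=C(C)C)C(C)(C)/C=C/C(C)=O | intermediate
12 | (1R,5R,6S)-5-acetyl-4,7,7-trimethyl-6-(2-oxopropyl)cyclohept-3-en-1-yl 3-methylbut-2-enoate (not isolated) | CC(C)=CC(=O)O[C@@H]1CC=C(C)[C@H](C(C)=O)[C@H](CC(C)=O)C1(C)C | intermediate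
13 | (1S,3R,7R)-10-hydroxy-2,2,6,10-tetramethyl-8-oxobicyclo[5.4.0]undec-5-en-3-yl 3-methylbut-2-enoate (cis-fused, C10 epimers, not isolated) | CC(C)=CC(=O)O[C@@H]1CC=C(C)[C@@H]2C(=O)CC(C)(O)C[C@@H]2C1(C)C | intermediate
14 | (1S,3R,7R)-2,2,6,10-tetramethyl-8-oxobicyclo[5.4.0]undeca-5,9-dien-3-yl 3-methylbut-2-enoate (cis-fused) | CC(C)=CC(=O)O[C@@H]1CC=C(C)[C@@H]2C(=O)C=C(C)C[C@@H]2C1(C)C | intermediate
15 | (1S,3R,5R,6S,7R)-5,6-epoxy-2,2,6,10-tetramethyl-8-oxobicyclo[5.4.0]undec-9-en-3-yl 3-methylbut-2-enoate | CC(C)=CC(=O)O[C@@H]1C[C@H]2O[C@@]2(C)[C@@H]3C(=O)C=C(C)C[C@@H]3C1(C)C | intermediate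
16 | 8-trimethylsilyloxy-8,10-diene (extended trimethylsilyl dienol ether) of 15 (not isolated) | CC(C)=CC(=O)O[C@@H]1C[C@H]2O[C@@]2(C)[C@@H]3C(O[Si](C)(C)C)=CC(C)=C[C@@H]3C1(C)C | intermediate
17 | (4R,5S,7R,9R,10R,11R)-1-oxo-9-(trimethylsilyloxy)longipin-2-en-7-yl 3-methylbut-2-enoate (not isolated) | CC(C)=CC(=O)O[C@@H]1C[C@@H](O[Si](C)(C)C)[C@@]2(C)[C@@H]3C(=O)C=C(C)[C@H]2[C@@H]3C1(C)C | intermediate
18 | (4R,5S,7R,9R,10R,11R)-9-hydroxy-1-oxolongipin-2-en-7-yl 3-methylbut-2-enoate | CC(C)=CC(=O)O[C@@H]1C[C@@H](O)[C@@]2(C)[C@@H]3C(=O)C=C(C)[C@H]2[C@@H]3C1(C)C | intermediate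
19 | 3-methylbutanoyl chloride (isovaleryl chloride) | CC(C)CC(Cl)=O | starting material
20 | (4R,5S,7R,9R,10R,11R)-9-(3-methylbutanoyloxy)-1-oxolongipin-2-en-7-yl 3-methylbut-2-enoate (CNP0214473.1) | CC(C)=CC(=O)O[C@@H]1C[C@@H](OC(=O)CC(C)C)[C@@]2(C)[C@@H]3C(=O)C=C(C)[C@H]2[C@@H]3C1(C)C | target

## Step count and risks

Total step count: 9. Longest linear sequence: 9 steps (1 → 20); compounds 5, 8, 10 and 19 are bought.

The three steps most likely to fail are steps 6, 8 and 3.

Step 6 is the least secure. The Michael addition must form a seven-membered ring at a neopentyl enone carbon, and it competes with 5-exo attack through the γ-carbon of the dienamine. Prolonged heating could also move the ring alkene of 14 into conjugation with the ketone, and a trans-fused isomer would have to be re-equilibrated. The fallback changes the order of bond formation and sets out from 9. Piperidinium acetate in benzene at 80 °C effects intramolecular aldol condensation of the ketone α-CH2 onto the non-enolisable aldehyde, closing the seven-membered ring first as the cross-conjugated dienone (1R)-5-acetyl-4,7,7-trimethylcyclohepta-3,5-dien-1-yl 3-methylbut-2-enoate F1. Intermolecular Mukaiyama–Michael addition of 2-(trimethylsilyloxy)propene (TiCl4, CH2Cl2, −78 °C) to the ring enone carbon, with kinetic protonation, gives diketone 12, here isolated. Pyrrolidine/AcOH then closes ring A, and the route is rejoined at 14.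

Step 8 can fail in two ways. Silylation may occur at the α′-CH, leading to β-elimination of the epoxide, or the activated epoxide may rearrange or eliminate before the C–C bond forms. The fallback replaces the silyl enol ether and Lewis acid by covalent amine activation and sets out from 15. Condensation with pyrrolidine (benzene, 4 Å sieves, rt) gives the extended dienamine 8-(pyrrolidin-1-yl)-8,10-diene of 15 F2. Warming with LiClO4 in MeCN at 40 °C lets its γ-carbon open the epoxide to the tricyclic iminium alkoxide F3. Aqueous AcOH hydrolysis rejoins the route at 18.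

Step 3 may give low enantioselectivity, because the aldehyde-derived enol silane is an untested partner for the chiral boron catalyst. The fallback uses an established ketene-acetal aldol followed by a reduction and sets out from 4. A stoichiometric Kiyooka aldol (N-tosyl-L-valine, BH3·THF, CH2Cl2, −78 °C) with (1-ethylsulfanyl-2-methylprop-1-enoxy)trimethylsilane gives S-ethyl (3R,5Z)-3-hydroxy-2,2,6-trimethyl-8-oxonon-5-enethioate F4. Fukuyama reduction (Et3SiH, Pd/C, acetone, rt) spares the ketone and the alkene and rejoins the route at 7.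

Further compounds
F1 | step 6 | (1R)-5-acetyl-4,7,7-trimethylcyclohepta-3,5-dien-1-yl 3-methylbut-2-enoate | CC(C)=CC(=O)O[C@@H]1CC=C(C)C(C(C)=O)=CC1(C)C
F2 | step 8 | 8-(pyrrolidin-1-yl)-8,10-diene (extended dienamine) of 15 | CC(C)=CC(=O)O[C@@H]1C[C@H]2O[C@@]2(C)[C@@H]3C(N4CCCC4)=CC(C)=C[C@@H]3C1(C)C
F3 | step 8 | N-[(4R,5S,7R,9R,10R,11R)-7-(3-methylbut-2-enoyloxy)-9-oxidolongipin-2-en-1-ylidene]pyrrolidinium (iminium alkoxide) | CC(C)=CC(=O)O[C@@H]1C[C@@H]([O-])[C@@]2(C)[C@@H]3C(=[N+]4CCCC4)C=C(C)[C@H]2[C@@H]3C1(C)C
F4 | step 3 | S-ethyl (3R,5Z)-3-hydroxy-2,2,6-trimethyl-8-oxonon-5-enethioate | CC(=O)C/C(C)=C\C[C@@H](O)C(C)(C)C(=O)SCC
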